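**Plan**
- Retrosynthesis: the C2–Br and C3–Br bonds are cut first (late electrophilic bromination), then the N–Boc bond, then both C–N bonds of the pyrrole ring (N1–C2 and N1–C7a) in a single operation, and last C2–C3 (Wittig homologation) and C3–C3a (formylation).
- Enabling feature: C4 (carrying Br) and C7a (carrying N1) are the two carbons that flank C3a, and C6–Br is para to C3a. The benzene ring of the indole is therefore a 2,4,6-tribromophenyl ring whose two equivalent ortho bromides become the retained C4–Br and the bromide spent on the N1–C7a bond.
- Forward: the benzene ring is bought as 1,3,5-tribromobenzene. C3 is attached by lithiation/formylation and C2 by methoxymethylene Wittig reaction and hydrolysis. One carbamate nitrogen is then bonded to C2 and to C7a, closing the pyrrole ring (the only ring formed). Boc removal and bromination at C3 and C2 finish the route.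
- Stereochemistry: the target has no stereocentre. The only geometric element on the way, the enecarbamate double bond, equilibrates and ends inside the aromatic ring.

Key step: step 4

Remark on the chemistry: aldehyde 7 is assumed to be too sensitive for storage and is carried crude into step 4 on the day it is made. The enol ether 6 and the enecarbamate 9 are handled as mixtures of geometric isomers.

**Step 1**
Reactants: 1 1,3,5-tribromobenzene; 2 N,N-dimethylformamide
Product: 4 2,4,6-tribromobenzaldehyde, via (2,4,6-tribromophenyl)lithium 3 (not isolated)
Conditions: lithium diisopropylamide (commercial solution, 1.05 equiv), THF, −78 °C; then DMF (3 equiv), −78 → 0 °C; 1 M aq. HCl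
Reagents that add atoms: N,N-dimethylformamide (2), CN(C)C=O
Why: Deprotonative lithiation followed by formylation of the aryllithium should work because each of the three equivalent ring hydrogens lies between two bromines and is acidic enough for the amide base at −78 °C, where neither bromine–lithium exchange nor aryne formation competes, and the aryllithium adds to DMF to give the aldehyde on acidic work-up.

**Step 2**
Reactants: 4 2,4,6-tribromobenzaldehyde; 5 (methoxymethyl)triphenylphosphonium chloride
Product: 6 1,3,5-tribromo-2-(2-methoxyethenyl)benzene (mixture of E and Z isomers)
Conditions: 5 (1.3 equiv), potassium tert-butoxide (1.25 equiv), THF, 0 °C; then 4, 0 °C → rt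
Reagents that add atoms: (methoxymethyl)triphenylphosphonium chloride (5), COC[P+](c1ccccc1)(c1ccccc1)c1ccccc1.[Cl-]
Why: The Wittig reaction of the unstabilised methoxymethylene ylide should add even to this 2,6-disubstituted benzaldehyde, and the isomer ratio is of no consequence because both enol ethers hydrolyse to the same aldehyde.

**Step 3**
Reactants: 6 1,3,5-tribromo-2-(2-methoxyethenyl)benzene
Product: 7 2-(2,4,6-tribromophenyl)acetaldehyde
Conditions: 2 M aq. HCl, THF, 60 °C, under argon; extractive work-up, used crude
Reagents that add atoms: water, O
Why: Acid-catalysed enol ether hydrolysis should proceed by C-protonation to an oxocarbenium ion, capture by water and loss of methanol from the hemiacetal, and the aryl bromides are inert to aqueous acid.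

**Step 4**
Reactants: 7 2-(2,4,6-tribromophenyl)acetaldehyde; 8 tert-butyl carbamate
Product: 10 tert-butyl 4,6-dibromo-1H-indole-1-carboxylate, via tert-butyl [2-(2,4,6-tribromophenyl)ethenyl]carbamate 9 (not isolated)
Conditions: 8 (0.95 equiv), PPTS (5 mol %), 4 Å molecular sieves, toluene, 80 °C; then, in the same flask, CuI (10 mol %), N,N'-dimethylethylenediamine (30 mol %), K2CO3 (2 equiv), 100 °C
Reagents that add atoms: tert-butyl carbamate (8), CC(C)(C)OC(N)=O
Why: The pyridinium acid catalyses addition of the carbamate nitrogen to the aldehyde and loss of water, and the N-Boc imine so formed tautomerises to enecarbamate 9 (N1–C2); K2CO3 then deprotonates the N–H, the diamine-ligated amidate of monovalent copper inserts into the neighbouring ortho C–Br bond, and reductive elimination forms N1–C7a. The closest known reactions are the acid-catalysed condensation of aldehydes with carbamates to enecarbamates, the Goldberg-type intramolecular amidation of 2-haloaryl enamides and enecarbamates to N-acylindoles, and the domino condensation/N-arylation of 2-(2-haloaryl) carbonyl compounds. The pyrrole ring closes by intramolecular aryl amidation through a six-membered cuprocycle (Cu, N1, C2, C3, C3a, C7a) that contracts to the five-membered ring on reductive elimination; only the isomer of 9 with nitrogen cis to the aryl group can close, and the isomers should interconvert through the N-Boc imine and through the delocalised aza-enolate. No stereocentre is formed. The step needs chemoselectivity among three aryl bromides: the two ortho bromides are equivalent by the symmetry of the ring, so insertion into either gives the same product, while the para bromide (the future C6–Br) cannot be reached by the tethered amidate. Carbamate 8 is the limiting reagent and is consumed before copper is added, so no free N–H nucleophile is left for intermolecular coupling at C4–Br or C6–Br, and the product carries no N–H either.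

**Step 5**
Reactants: 10 tert-butyl 4,6-dibromo-1H-indole-1-carboxylate
Product: 11 4,6-dibromo-1H-indole
Conditions: TFA/CH2Cl2 (1:4), 0 °C → rt; aq. NaHCO3
Reagents that add atoms: none
Why: Acidolysis of the tert-butyl carbamate should proceed by protonation, loss of the tert-butyl cation as 2-methylpropene and decarboxylation of the indole-1-carboxylic acid, the two bromines making the indole too electron-poor to oligomerise in acid at this temperature.

**Step 6**
Reactants: 11 4,6-dibromo-1H-indole; 12 N-bromosuccinimide
Product: 14 2,3,4,6-tetrabromo-1H-indole, via 3,4,6-tribromo-1H-indole 13 (not isolated)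
Conditions: NBS (1.0 equiv), anhydrous THF, 0 °C; then NBS (1.05 equiv), 0 °C → rt, dark; aq. Na2S2O3, rapid chromatography on base-washed silica
Reagents that add atoms: N-bromosuccinimide (12), O=C1CCC(=O)N1Br
Why: In this electrophilic aromatic bromination the pyrrole ring remains the most electron-rich part of the molecule, so C3 should react first, and the second equivalent should brominate the 3-bromoindole at C2 (directly or through a 3,3-dibromoindolenine and 1,2-shift of bromine), while the dibrominated benzene ring is deactivated and stays untouched.

**Compound list**
1 | 1,3,5-tribromobenzene | Brc1cc(Br)cc(Br)c1 | starting material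
2 | N,N-dimethylformamide | CN(C)C=O | starting material
3 | (2,4,6-tribromophenyl)lithium | [Li]c1c(Br)cc(Br)cc1Br | intermediate (not isolated)
4 | 2,4,6-tribromobenzaldehyde | O=Cc1c(Br)cc(Br)cc1Br | intermediate
5 | (methoxymethyl)triphenylphosphonium chloride | COC[P+](c1ccccc1)(c1ccccc1)c1ccccc1.[Cl-] | starting material
6 | 1,3,5-tribromo-2-(2-methoxyethenyl)benzene (E/Z mixture) | COC=Cc1c(Br)cc(Br)cc1Br | intermediate
7 | 2-(2,4,6-tribromophenyl)acetaldehyde | O=CCc1c(Br)cc(Br)cc1Br | intermediate
8 | tert-butyl carbamate | CC(C)(C)OC(N)=O | starting material
9 | tert-butyl [2-(2,4,6-tribromophenyl)ethenyl]carbamate (E/Z mixture, closes through the Z isomer) | CC(C)(C)OC(=O)NC=Cc1c(Br)cc(Br)cc1Br | intermediate (not isolated)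
10 | tert-butyl 4,6-dibromo-1H-indole-1-carboxylate | CC(C)(C)OC(=O)n1ccc2c(Br)cc(Br)cc21 | intermediate
11 | 4,6-dibromo-1H-indole | Brc1cc(Br)c2cc[nH]c2c1 | intermediate
12 | N-bromosuccinimide | O=C1CCC(=O)N1Br | starting material
13 | 3,4,6-tribromo-1H-indole | Brc1cc(Br)c2c(Br)c[nH]c2c1 | intermediate (not isolated)
14 | 2,3,4,6-tetrabromo-1H-indole | Brc1cc(Br)c2c(Br)c(Br)[nH]c2c1 | target

**Step count**
Total steps: 6. Longest linear sequence: 6 steps (1 → 4 → 6 → 7 → 10 → 11 → 14).

**Steps most likely to fail**

Step 4. The dehydrative condensation may stall at the hemiaminal or at the bis-carbamate aminal, the aldehyde may self-condense, the Boc group may be lost under warm acid, and unreacted aldehyde may tie up the diamine ligand as an imidazolidine. The fallback sets out from 7 and makes the N1–C2 bond through a sulfonyl-activated adduct instead of by direct dehydration. Aldehyde 7, carbamate 8 and sodium benzenesulfinate in aqueous formic acid/methanol at room temperature should deposit tert-butyl [1-(benzenesulfonyl)-2-(2,4,6-tribromophenyl)ethyl]carbamate F1 (racemic). K2CO3 in THF should then eliminate benzenesulfinate to the N-Boc imine, which tautomerises to 9. After filtration from the sulfinate salt, 9 is closed with CuI, N,N'-dimethylethylenediamine and K2CO3 in toluene as before. The fallback comes back to the route at 10.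

Step 6. The second bromination may be slow at C2 of a deactivated 3-bromoindole crowded by the C4 bromine, traces of water may divert the bromoindolenine towards oxindole-type products, and the N–H dibromoindole may decompose on silica or in light. The fallback sets out from 13, isolated after the first equivalent of NBS, and installs the C2 bromine by deoxybromination of a lactam. Acid hydrolysis of 13 (85 % H3PO4, 2-methoxyethanol, 100 °C) should give 4,6-dibromo-1,3-dihydro-2H-indol-2-one F2. POBr3 with imidazole in 1,2-dichloroethane at 80 °C should convert it into 2,4,6-tribromo-1H-indole F3. One equivalent of NBS in THF at 0 °C should then brominate the free C3. The fallback comes back to the route at 14.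

Step 3. Aldol self-condensation and air oxidation of the arylacetaldehyde may erode the material during hydrolysis and isolation. The fallback sets out from 6 and bypasses the free aldehyde. Acid-catalysed addition of carbamate 8 across the enol ether (PPTS, toluene, 60 °C) should give tert-butyl [1-methoxy-2-(2,4,6-tribromophenyl)ethyl]carbamate F4 (racemic). Continued heating with PPTS over 5 Å molecular sieves should expel methanol to give 9. The fallback comes back to the route at 9, which is closed to 10 in the same flask under the copper conditions of step 4.

**Further compounds**
F1 | step 4 | tert-butyl [1-(benzenesulfonyl)-2-(2,4,6-tribromophenyl)ethyl]carbamate (racemic) | CC(C)(C)OC(=O)NC(Cc1c(Br)cc(Br)cc1Br)S(=O)(=O)c1ccccc1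
F2 | step 6 | 4,6-dibromo-1,3-dihydro-2H-indol-2-one | O=C1Cc2c(Br)cc(Br)cc2N1
F3 | step 6 | 2,4,6-tribromo-1H-indole | Brc1cc(Br)c2cc(Br)[nH]c2c1
F4 | step 3 | tert-butyl [1-methoxy-2-(2,4,6-tribromophenyl)ethyl]carbamate (racemic) | COC(Cc1c(Br)cc(Br)cc1Br)NC(=O)OC(C)(C)C
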